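**Retrosynthetic overview**
- The butenolide is the only ring and is formed last. Its C5–O bond and C3=C4 double bond both come from a terminal alkyne and 2-(diethoxyphosphoryl)propanoic acid in one gold-catalysed oxidative annulation (new step).
- The annulation substrate, (S)-octadec-17-yn-2-yl acetate, comes from acetylation of (S)-octadec-17-yn-2-ol.
- The terminal alkyne comes from an alkyne zipper isomerisation of (S)-octadec-4-yn-2-ol.
- The C3–C4 bond and the (S) stereocentre come from lithium pentadecynide and (S)-propylene oxide (chiral pool).

Assumption: the target is read as (2S)-16-(4-methyl-5-oxo-2,5-dihydrofuran-3-yl)hexadecan-2-yl acetate (14 CH2 between carbinol carbon and ring), and on the line "Reagents that add atoms" a reagent whose atom stands only in a numbered, not isolated intermediate is also named and marked as such.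

**Route**

Step 1
Reactants: 1 pentadec-1-yne; 2 (S)-2-methyloxirane ((S)-propylene oxide)
Product: 4 (S)-octadec-4-yn-2-ol, via lithium pentadec-1-yn-1-ide 3 (not isolated)
Conditions: n-BuLi, THF, −78 °C; BF3·OEt2; then 2, −78 °C; H2O
Reagents that add atoms: n-butyllithium, [Li]CCCC (its Li stands only in intermediate 3)
Why: Yamaguchi–Hirao alkynylation, an SN2 opening of the terminal epoxide at its CH2 carbon by the BF3-activated lithium acetylide; the C–O bond at the stereocentre is not touched, so the (S) configuration of 2 is carried over unchanged.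

Step 2
Reactants: 4 (S)-octadec-4-yn-2-ol
Product: 5 (S)-octadec-17-yn-2-ol
Conditions: KH, H2N(CH2)3NH2 (KAPA, 4 equiv), THF, 0 °C → rt; H2O
Reagents that add atoms: none
Why: Alkyne zipper reaction, in which propargyl/allenyl anion equilibria walk the triple bond away from the alkoxide to the chain end, where irreversible deprotonation of the terminal alkyne drains the equilibrium; the carbinol C–H next to the alkoxide is not deprotonated, so the stereocentre is retained.

Step 3
Reactants: 5 (S)-octadec-17-yn-2-ol
Product: 6 (S)-octadec-17-yn-2-yl acetate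
Conditions: Ac2O, pyridine, DMAP (cat.), CH2Cl2, 0 °C → rt
Reagents that add atoms: acetic anhydride, CC(=O)OC(C)=O
Why: DMAP-catalysed O-acylation of a secondary alcohol, which does not break the C–O bond at the stereocentre (retention) and masks the OH that would otherwise trap the gold carbene of step 4.

Step 4
Reactants: 6 (S)-octadec-17-yn-2-yl acetate; 7 2-(diethoxyphosphoryl)propanoic acid (racemic, 1.5 equiv)
Product: 9 (2S)-16-(4-methyl-5-oxo-2,5-dihydrofuran-3-yl)hexadecan-2-yl acetate (target), via keto phosphonate ester 8 (not isolated)
Conditions: Mor-DalPhosAuCl/AgNTf2 (5 mol %), 8-methylquinoline N-oxide (1.5 equiv), PhCl, rt; then LiCl, DBU, MeCN, 0 °C → rt (one pot)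
Reagents that add atoms: 8-methylquinoline N-oxide, Cc1cccc2ccc[n+]([O-])c12 (its O is the ketone O of intermediate 8 and leaves again in the phosphate; no atom of it stays in 9)
Why: Proposed new method: a gold-catalysed oxidative [3+2] butenolide annulation of a terminal alkyne with an α-phosphono carboxylic acid. The cationic P,N-ligated Au(I) activates the alkyne, the N-oxide adds at the internal carbon (Markovnikov) and N–O cleavage gives an α-oxo gold carbene at the terminal carbon; O–H insertion of acid 7 into this carbene gives the acyloxymethyl ketone 8 (C5–O bond). LiCl/DBU then triggers an intramolecular Horner–Wadsworth–Emmons reaction of the phosphonate onto the ketone, which closes the ring and places the C3=C4 double bond, with no E/Z question because the alkene is endocyclic. The closest known reaction types are the Au/N-oxide oxidation of terminal alkynes with carboxylic-acid trapping of the α-oxo gold carbene and the intramolecular HWE butenolide synthesis from α-(phosphonoacyloxy) ketones; the new part is the use of a phosphono acid as the carbene trap and the merger into one annulation. No stereocentre is formed and the remote (S)-acetate is inert to both stages.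

**Compound list**
1 | pentadec-1-yne | C#CCCCCCCCCCCCCC | starting material
2 | (S)-2-methyloxirane ((S)-propylene oxide) | C[C@H]1CO1 | starting material
3 | lithium pentadec-1-yn-1-ide | [Li]C#CCCCCCCCCCCCCC | intermediate
4 | (S)-octadec-4-yn-2-ol | C[C@H](O)CC#CCCCCCCCCCCCCC | intermediate
5 | (S)-octadec-17-yn-2-ol | C[C@H](O)CCCCCCCCCCCCCCC#C | intermediate
6 | (S)-octadec-17-yn-2-yl acetate | CC(=O)O[C@@H](C)CCCCCCCCCCCCCCC#C | intermediate
7 | 2-(diethoxyphosphoryl)propanoic acid (racemic) | CCOP(=O)(OCC)C(C)C(=O)O | starting material
8 | (2S)-18-{[2-(diethoxyphosphoryl)propanoyl]oxy}-17-oxooctadecan-2-yl acetate (keto phosphonate ester, both epimers at the P-bearing carbon) | CC(=O)O[C@@H](C)CCCCCCCCCCCCCCC(=O)COC(=O)C(C)P(=O)(OCC)OCC | intermediate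
9 | (2S)-16-(4-methyl-5-oxo-2,5-dihydrofuran-3-yl)hexadecan-2-yl acetate | CC(=O)O[C@@H](C)CCCCCCCCCCCCCCC1=C(C)C(=O)OC1 | target

**Totals**
Total step count: 4. Longest linear sequence: 4 steps (1 → 4 → 5 → 6 → 9).

**Steps most likely to fail**

Step 4 (proposed new step). Risks: the phosphoryl group or the excess acid may slow the gold catalyst, the carbene may be over-oxidised to the keto aldehyde, or the base stage may be slow in the mixed medium. The fallback uses known chemistry only, sets out from 6 and comes back to the route at 8, which is then isolated. Compound 6 is brominated at the alkyne terminus (NBS, cat. AgNO3, acetone, rt) to (S)-18-bromooctadec-17-yn-2-yl acetate F1. Regioselective catalytic hydration of the bromoalkyne (cat. Ph3PAuNTf2, wet 1,4-dioxane, rt) gives the bromomethyl ketone (S)-18-bromo-17-oxooctadecan-2-yl acetate F2. SN2 displacement of bromide by the potassium carboxylate of 7 (K2CO3, DMF, rt) gives 8. The LiCl/DBU conditions of step 4 (or K2CO3/18-crown-6, toluene) then close 8 to 9 by intramolecular HWE.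

Step 2 (alkyne zipper over 13 positions). Risks: incomplete migration or poor solubility of the C18 alkoxide in diaminopropane, and partial erosion of ee on long exposure. The fallback drops the alkyne strategy for a B-alkyl Suzuki coupling; it sets out from 2 and comes back at 9. Commercial 13-bromotridec-1-ene is converted (Mg, THF) into tridec-12-en-1-ylmagnesium bromide F3. This opens 2 at its CH2 carbon (CuI 10 mol %, THF, −30 °C) to give (S)-hexadec-15-en-2-ol F4. Acetylation (Ac2O, pyridine, DMAP) gives (S)-hexadec-15-en-2-yl acetate F5. Anti-Markovnikov hydroboration with 9-BBN-H (THF, rt) gives (S)-16-(9-borabicyclo[3.3.1]nonan-9-yl)hexadecan-2-yl acetate F6, used in solution. Separately, commercial 4-hydroxy-3-methylfuran-2(5H)-one is triflated (Tf2O, iPr2NEt, CH2Cl2, −78 °C) to 4-methyl-5-oxo-2,5-dihydrofuran-3-yl trifluoromethanesulfonate F7. Suzuki–Miyaura coupling of F6 with F7 (PdCl2(dppf), K3PO4, THF/DMF/H2O, rt) gives 9 directly.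

Step 1 (epoxide alkynylation). Risks: BF3-induced oligomerisation or halohydrin formation from the volatile epoxide, and poor solubility of the C15 acetylide at −78 °C. The fallback sets the stereocentre by catalytic asymmetric reduction instead of the chiral pool; it sets out from 1 (through acetylide 3, made as in step 1) and comes back at 5. Acetylide 3 is acylated with N-methoxy-N-methylacetamide (THF, −78 → 0 °C; NH4Cl) to octadec-3-yn-2-one F8. Noyori transfer hydrogenation (RuCl[(S,S)-TsDPEN](p-cymene) 1 mol %, iPrOH, rt) gives (S)-octadec-3-yn-2-ol F9. The KAPA conditions of step 2 then move the triple bond of this propargylic alcohol from C3 to C17 and give 5.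

**Further compounds**
F1 | step 4 | (S)-18-bromooctadec-17-yn-2-yl acetate | CC(=O)O[C@@H](C)CCCCCCCCCCCCCCC#CBr
F2 | step 4 | (S)-18-bromo-17-oxooctadecan-2-yl acetate | CC(=O)O[C@@H](C)CCCCCCCCCCCCCCC(=O)CBr
F3 | step 2 | tridec-12-en-1-ylmagnesium bromide | C=CCCCCCCCCCCC[Mg]Br
F4 | step 2 | (S)-hexadec-15-en-2-ol | C[C@H](O)CCCCCCCCCCCCC=C
F5 | step 2 | (S)-hexadec-15-en-2-yl acetate | CC(=O)O[C@@H](C)CCCCCCCCCCCCC=C
F6 | step 2 | (S)-16-(9-borabicyclo[3.3.1]nonan-9-yl)hexadecan-2-yl acetate | CC(=O)O[C@@H](C)CCCCCCCCCCCCCCB1C2CCCC1CCC2
F7 | step 2 | 4-methyl-5-oxo-2,5-dihydrofuran-3-yl trifluoromethanesulfonate | CC1=C(OS(=O)(=O)C(F)(F)F)COC1=O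
F8 | step 1 | octadec-3-yn-2-one | CC(=O)C#CCCCCCCCCCCCCCC
F9 | step 1 | (S)-octadec-3-yn-2-ol | C[C@H](O)C#CCCCCCCCCCCCCCC
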